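**Retrosynthetic overview**

1. Locants: ring C1(=O)–C2=C3–C4(OH)–C5(OH)–C6(OH)(chain); side chain C1′ (on C6) to C21′ with the Z-alkene at C12′=C13′. The end game is acid removal of one silyl ether and one acetonide, preceded by Saegusa–Ito desaturation to install C2=C3.
2. Key disconnection: the C13′(sp2)–C14′(sp3) bond, made by nickel-electrocatalytic decarboxylative alkenylation of the ring-bearing (Z)-alkenyl iodide 14 (C19) with the N-acyloxyphthalimide of nonanoic acid 16 (C9). This completes the C27 skeleton in one operation.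
3. Enabling feature: the isolated (Z)-C12′=C13′ alkene is insulated from the C1–C6 ring by eleven methylenes (C1′–C11′), and C13′ carries an unbranched primary n-octyl group (C14′–C21′), that is, nonanoic acid minus CO2 on a stereodefined alkenyl halide.
4. 14 comes from an iodoalkyne, itself from a TIPS-alkyne. The C5/C6 stereocentres come from OsO4 dihydroxylation of a 2-alkyl-4-silyloxycyclohexenone anti to the C4 silyl ether. C6–C1′ comes from a B-alkyl Suzuki coupling of a 2-iodoenone with a C13 enyne. C4 comes from asymmetric transfer hydrogenation.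
5. Rings: the carbocycle is present in the first compound and is never opened. The only ring formed is the temporary dioxolane (step 8), removed in step 14.

Key step: step 12

Assumption: in compounds 10–18 the ring is numbered from the ketone, so their C2/C3/C4 are C6/C5/C4 of the target; the hydride-transfer sense in step 1 is taken from the usual model for aryl/alkenyl ketones, and the antipodal ligand would be used if the opposite sense were found.

**Route**

Step 1
Reactants: 1 1,4-dioxaspiro[4.5]dec-6-en-8-one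
Product: 2 (8S)-1,4-dioxaspiro[4.5]dec-6-en-8-ol
Conditions: RuCl[(S,S)-TsDPEN](p-cymene) (cat.), HCO2Na, n-Bu4NCl, CH2Cl2/H2O, rt
Reagents that add atoms: none
Why: Noyori asymmetric transfer hydrogenation should reduce the enone C=O 1,2-selectively, the (S,S)-ligand delivering hydride to the face that gives the (S)-allylic alcohol (the alkenyl group plays the role of the aryl group in the CH/π model), which sets C4 of the target.

Step 2
Reactants: 2 (8S)-1,4-dioxaspiro[4.5]dec-6-en-8-ol
Product: 3 tert-butyl{[(8S)-1,4-dioxaspiro[4.5]dec-6-en-8-yl]oxy}dimethylsilane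
Conditions: TBSCl, imidazole, DMF, rt
Reagents that add atoms: tert-butyldimethylsilyl chloride, CC(C)(C)[Si](C)(C)Cl
Why: Standard silylation of a secondary allylic alcohol should proceed without touching the stereocentre, and the bulky silyl ether later serves as the control element for the dihydroxylation.

Step 3
Reactants: 3 tert-butyl{[(8S)-1,4-dioxaspiro[4.5]dec-6-en-8-yl]oxy}dimethylsilane
Product: 4 (4S)-4-[(tert-butyldimethylsilyl)oxy]cyclohex-2-en-1-one
Conditions: montmorillonite K-10, wet CH2Cl2, rt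
Reagents that add atoms: water, O
Why: Mild solid-acid ketal hydrolysis should release the ketone, now conjugated with the ring alkene, without cleaving the silyl ether or eliminating silanol.

Step 4
Reactants: 4 (4S)-4-[(tert-butyldimethylsilyl)oxy]cyclohex-2-en-1-one
Product: 5 (4S)-4-[(tert-butyldimethylsilyl)oxy]-2-iodocyclohex-2-en-1-one
Conditions: I2, pyridine/CH2Cl2, 0 °C → rt
Reagents that add atoms: iodine, II
Why: α-Iodination of an enone by conjugate addition of pyridine, iodination of the enolate and elimination should give the 2-iodoenone with the C4 stereocentre untouched.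

Step 5
Reactants: 6 11-bromoundec-1-ene; 7 ethynyltri(propan-2-yl)silane
Product: 8 tri(propan-2-yl)(tridec-12-en-1-yn-1-yl)silane
Conditions: 7, n-BuLi, THF, −78 → 0 °C; then 6, DMPU, 0 °C → rt
Reagents that add atoms: none
Why: SN2 alkylation of a lithium silylacetylide with a primary bromide in a dipolar cosolvent is reliable, and the terminal alkene is inert.

Step 6
Reactants: 8 tri(propan-2-yl)(tridec-12-en-1-yn-1-yl)silane; 5 (4S)-4-[(tert-butyldimethylsilyl)oxy]-2-iodocyclohex-2-en-1-one
Product: 10 (4S)-4-[(tert-butyldimethylsilyl)oxy]-2-[13-(triisopropylsilyl)tridec-12-yn-1-yl]cyclohex-2-en-1-one, via B-alkyl-9-BBN 9 (not isolated)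
Conditions: 8, 9-BBN, THF, 0 °C → rt; then 5, Pd(dppf)Cl2 (cat.), AsPh3 (cat.), Cs2CO3, DMF/H2O, rt
Reagents that add atoms: none
Why: In this B-alkyl Suzuki–Miyaura coupling, 9-BBN should hydroborate only the terminal alkene (anti-Markovnikov; the TIPS-alkyne is too hindered), and the borane should transmetallate to the alkenyl–Pd(II) species from the 2-iodoenone at room temperature, so the γ-silyloxy enone survives.

Step 7
Reactants: 10 (4S)-4-[(tert-butyldimethylsilyl)oxy]-2-[13-(triisopropylsilyl)tridec-12-yn-1-yl]cyclohex-2-en-1-one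
Product: 11 (2R,3R,4S)-4-[(tert-butyldimethylsilyl)oxy]-2,3-dihydroxy-2-[13-(triisopropylsilyl)tridec-12-yn-1-yl]cyclohexan-1-one
Conditions: K2OsO4·2H2O (cat.), NMO, citric acid, t-BuOH/H2O, rt
Reagents that add atoms: N-methylmorpholine N-oxide, C[N+]1([O-])CCOCC1; water, O; osmium tetroxide (catalytic oxygen carrier), O=[Os](=O)(=O)=O
Why: In this Upjohn dihydroxylation, OsO4 should add suprafacially to C2=C3 from the face anti to the adjacent C4 silyl ether, which sets the quaternary C2–OH and the C3–OH cis to each other and trans to C4–O (C6 and C5 of the target), while the hindered silylalkyne is not attacked.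

Step 8
Reactants: 11 (2R,3R,4S)-4-[(tert-butyldimethylsilyl)oxy]-2,3-dihydroxy-2-[13-(triisopropylsilyl)tridec-12-yn-1-yl]cyclohexan-1-one
Product: 12 (2R,3R,4S)-4-[(tert-butyldimethylsilyl)oxy]-2,3-(isopropylidenedioxy)-2-[13-(triisopropylsilyl)tridec-12-yn-1-yl]cyclohexan-1-one
Conditions: 2,2-dimethoxypropane, PPTS (cat.), CH2Cl2, rt
Reagents that add atoms: 2,2-dimethoxypropane, COC(C)(C)OC
Why: Acid-catalysed transketalisation should close the cis-fused dioxolane over the tertiary and secondary hydroxyls, and the quaternary α-carbon prevents any β-elimination.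

Step 9
Reactants: 12 (2R,3R,4S)-4-[(tert-butyldimethylsilyl)oxy]-2,3-(isopropylidenedioxy)-2-[13-(triisopropylsilyl)tridec-12-yn-1-yl]cyclohexan-1-one
Product: 13 (2R,3R,4S)-4-[(tert-butyldimethylsilyl)oxy]-2-(13-iodotridec-12-yn-1-yl)-2,3-(isopropylidenedioxy)cyclohexan-1-one
Conditions: NIS, AgF, MeCN, rt, dark
Reagents that add atoms: N-iodosuccinimide, O=C1CCC(=O)N1I
Why: In this silver(I)-mediated desilylative iodination, AgF should convert the silylalkyne into a silver acetylide that NIS iodinates in the same flask, and the poorly soluble fluoride source should spare the secondary silyl ether.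

Step 10
Reactants: 13 (2R,3R,4S)-4-[(tert-butyldimethylsilyl)oxy]-2-(13-iodotridec-12-yn-1-yl)-2,3-(isopropylidenedioxy)cyclohexan-1-one
Product: 14 (2R,3R,4S)-4-[(tert-butyldimethylsilyl)oxy]-2-[(12Z)-13-iodotridec-12-en-1-yl]-2,3-(isopropylidenedioxy)cyclohexan-1-one
Conditions: KO2CN=NCO2K, AcOH, pyridine, MeOH, rt
Reagents that add atoms: none
Why: Diimide reduction (diimide from acid-induced decarboxylation of azodicarboxylate) should transfer H2 in a concerted syn fashion to the iodoalkyne and give the (Z)-1-iodoalkene, while the ketone is untouched because neither a hydride nor a hydrazine nucleophile is present.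

Step 11
Reactants: 15 nonanoic acid
Product: 16 1,3-dioxoisoindolin-2-yl nonanoate
Conditions: N-hydroxyphthalimide, DIC, DMAP (cat.), CH2Cl2, rt
Reagents that add atoms: N-hydroxyphthalimide, ON1C(=O)c2ccccc2C1=O
Why: Carbodiimide esterification should give the redox-active N-acyloxyphthalimide cleanly.

Step 12
Reactants: 14 (2R,3R,4S)-4-[(tert-butyldimethylsilyl)oxy]-2-[(12Z)-13-iodotridec-12-en-1-yl]-2,3-(isopropylidenedioxy)cyclohexan-1-one; 16 1,3-dioxoisoindolin-2-yl nonanoate
Product: 17 (2R,3R,4S)-4-[(tert-butyldimethylsilyl)oxy]-2-[(12Z)-henicos-12-en-1-yl]-2,3-(isopropylidenedioxy)cyclohexan-1-one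
Conditions: 16 (excess), NiCl2·6H2O (cat.), 2,2′-bipyridine (cat.), AgNO3 (0.3 equiv), LiCl, DMF, Mg(+)/RVC(−), constant current, undivided cell, rt
Reagents that add atoms: none
Why: Cathodically reduced Ni(bpy) should insert into the C–I bond of 14 with retention to give a (Z)-alkenyl–Ni(II) species, while single-electron reduction of 16 (by low-valent nickel or at the silver-nanoparticle-coated cathode) expels phthalimide anion and CO2 to give the primary octyl radical; radical capture and reductive elimination from Ni(III) form the C13′–C14′ bond, with the Mg anode supplying the electrons. The closest known reaction type is the nickel-electrocatalytic decarboxylative alkenylation of redox-active esters with alkenyl halides. No ring is closed and no stereocentre is created, and the existing C2/C3/C4 triad is eleven methylenes away and untouched. The selectivity needed is retention of the Z geometry, which is secured because oxidative addition and reductive elimination at nickel are stereoretentive at room temperature and the alkenyl carbon never becomes a free radical. Cross-coupling over homo-coupling is secured by the excess of the inexpensive ester and the slow, surface-mediated generation of the radical. The free ketone, the silyl ether and the dioxolane should be tolerated because no stoichiometric organometallic nucleophile or base is present, and the enone is unveiled only afterwards so that no Michael acceptor can intercept the alkyl radical.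

Step 13
Reactants: 17 (2R,3R,4S)-4-[(tert-butyldimethylsilyl)oxy]-2-[(12Z)-henicos-12-en-1-yl]-2,3-(isopropylidenedioxy)cyclohexan-1-one
Product: 19 (4S,5R,6R)-4-[(tert-butyldimethylsilyl)oxy]-6-[(12Z)-henicos-12-en-1-yl]-5,6-(isopropylidenedioxy)cyclohex-2-en-1-one, via trimethylsilyl enol ether 18 (not isolated)
Conditions: LDA, TMSCl, THF, −78 °C; then Pd(OAc)2, MeCN, rt
Reagents that add atoms: none
Why: In this Saegusa–Ito oxidation, deprotonation can occur only at the CH2 flanking the ketone (the other α-carbon is quaternary), and the silyl enol ether should give an oxa-π-allyl palladium(II) species that undergoes β-hydride elimination to the enone without affecting any stereocentre or the remote Z-alkene.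

Step 14
Reactants: 19 (4S,5R,6R)-4-[(tert-butyldimethylsilyl)oxy]-6-[(12Z)-henicos-12-en-1-yl]-5,6-(isopropylidenedioxy)cyclohex-2-en-1-one
Product: 20 (4S,5R,6R)-4,5,6-trihydroxy-6-[(12Z)-henicos-12-en-1-yl]cyclohex-2-en-1-one
Conditions: TFA/H2O (9:1), 0 °C → rt
Reagents that add atoms: none
Why: Aqueous acid hydrolysis should cleave both the dioxolane and the silyl ether at the acetal carbon and at silicon respectively, so all three C–O bonds and stereocentres are retained, and C6 has no hydrogen through which the product could dehydrate towards an arene.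

**Compound list**

1 | 1,4-dioxaspiro[4.5]dec-6-en-8-one | O=C1C=CC2(CC1)OCCO2 | starting material
2 | (8S)-1,4-dioxaspiro[4.5]dec-6-en-8-ol | O[C@@H]1C=CC2(CC1)OCCO2 | intermediate
3 | tert-butyl{[(8S)-1,4-dioxaspiro[4.5]dec-6-en-8-yl]oxy}dimethylsilane | CC(C)(C)[Si](C)(C)O[C@@H]1C=CC2(CC1)OCCO2 | intermediate
4 | (4S)-4-[(tert-butyldimethylsilyl)oxy]cyclohex-2-en-1-one | CC(C)(C)[Si](C)(C)O[C@@H]1C=CC(=O)CC1 | intermediate
5 | (4S)-4-[(tert-butyldimethylsilyl)oxy]-2-iodocyclohex-2-en-1-one | CC(C)(C)[Si](C)(C)O[C@@H]1C=C(I)C(=O)CC1 | intermediate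
6 | 11-bromoundec-1-ene | C=CCCCCCCCCCBr | starting material
7 | ethynyltri(propan-2-yl)silane | C#C[Si](C(C)C)(C(C)C)C(C)C | starting material
8 | tri(propan-2-yl)(tridec-12-en-1-yn-1-yl)silane | C=CCCCCCCCCCC#C[Si](C(C)C)(C(C)C)C(C)C | intermediate
9 | 9-[13-(triisopropylsilyl)tridec-12-yn-1-yl]-9-borabicyclo[3.3.1]nonane (not isolated) | CC(C)[Si](C(C)C)(C(C)C)C#CCCCCCCCCCCCB1C2CCCC1CCC2 | intermediate
10 | (4S)-4-[(tert-butyldimethylsilyl)oxy]-2-[13-(triisopropylsilyl)tridec-12-yn-1-yl]cyclohex-2-en-1-one | CC(C)(C)[Si](C)(C)O[C@@H]1C=C(CCCCCCCCCCCC#C[Si](C(C)C)(C(C)C)C(C)C)C(=O)CC1 | intermediate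
11 | (2R,3R,4S)-4-[(tert-butyldimethylsilyl)oxy]-2,3-dihydroxy-2-[13-(triisopropylsilyl)tridec-12-yn-1-yl]cyclohexan-1-one | CC(C)[Si](C(C)C)(C(C)C)C#CCCCCCCCCCCC[C@]1(O)C(=O)CC[C@H](O[Si](C)(C)C(C)(C)C)[C@H]1O | intermediate
12 | (2R,3R,4S)-4-[(tert-butyldimethylsilyl)oxy]-2,3-(isopropylidenedioxy)-2-[13-(triisopropylsilyl)tridec-12-yn-1-yl]cyclohexan-1-one | CC(C)[Si](C(C)C)(C(C)C)C#CCCCCCCCCCCC[C@]1(OC(C)(C)O2)C(=O)CC[C@H](O[Si](C)(C)C(C)(C)C)[C@H]12 | intermediate
13 | (2R,3R,4S)-4-[(tert-butyldimethylsilyl)oxy]-2-(13-iodotridec-12-yn-1-yl)-2,3-(isopropylidenedioxy)cyclohexan-1-one | IC#CCCCCCCCCCCC[C@]1(OC(C)(C)O2)C(=O)CC[C@H](O[Si](C)(C)C(C)(C)C)[C@H]12 | intermediate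
14 | (2R,3R,4S)-4-[(tert-butyldimethylsilyl)oxy]-2-[(12Z)-13-iodotridec-12-en-1-yl]-2,3-(isopropylidenedioxy)cyclohexan-1-one | I/C=C\CCCCCCCCCCC[C@]1(OC(C)(C)O2)C(=O)CC[C@H](O[Si](C)(C)C(C)(C)C)[C@H]12 | intermediate
15 | nonanoic acid | CCCCCCCCC(=O)O | starting material
16 | 1,3-dioxoisoindolin-2-yl nonanoate | CCCCCCCCC(=O)ON1C(=O)c2ccccc2C1=O | intermediate
17 | (2R,3R,4S)-4-[(tert-butyldimethylsilyl)oxy]-2-[(12Z)-henicos-12-en-1-yl]-2,3-(isopropylidenedioxy)cyclohexan-1-one | CCCCCCCC/C=C\CCCCCCCCCCC[C@]1(OC(C)(C)O2)C(=O)CC[C@H](O[Si](C)(C)C(C)(C)C)[C@H]12 | intermediate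
18 | trimethylsilyl enol ether of 17 (C1–OSiMe3, C1=C6; not isolated) | CCCCCCCC/C=C\CCCCCCCCCCC[C@]1(OC(C)(C)O2)C(O[Si](C)(C)C)=CC[C@H](O[Si](C)(C)C(C)(C)C)[C@H]12 | intermediate
19 | (4S,5R,6R)-4-[(tert-butyldimethylsilyl)oxy]-6-[(12Z)-henicos-12-en-1-yl]-5,6-(isopropylidenedioxy)cyclohex-2-en-1-one | CCCCCCCC/C=C\CCCCCCCCCCC[C@]1(OC(C)(C)O2)C(=O)C=C[C@H](O[Si](C)(C)C(C)(C)C)[C@H]12 | intermediate
20 | (4S,5R,6R)-4,5,6-trihydroxy-6-[(12Z)-henicos-12-en-1-yl]cyclohex-2-en-1-one | CCCCCCCC/C=C\CCCCCCCCCCC[C@]1(O)C(=O)C=C[C@H](O)[C@H]1O | target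

**Step count and risks**

Total steps: 14. Longest linear sequence: 12 (steps 1–4, 6–10, 12–14); steps 5 and 11 are side branches.

Steps most likely to fail:

Step 12. The coupling may suffer from partial Z-to-E isomerisation at nickel, reductive homodimerisation of the alkenyl iodide, or premature reduction of the ester radical so that cross-coupling stalls. The fallback makes the same bond by a two-electron, stereoretentive B-alkyl Suzuki–Miyaura coupling. Oct-1-ene would be hydroborated with 9-BBN in THF to 9-octyl-9-borabicyclo[3.3.1]nonane F1, which would be coupled with 14 using Pd(dppf)Cl2, AsPh3 and Cs2CO3 in DMF/THF/H2O at rt. It sets out from 14 and comes back to the route at 17.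

Step 7. Osmylation of the electron-poor, trisubstituted enone may be very slow, and facial selectivity may be eroded. The fallback changes the oxidation level of the substrate. Setting out from 10, Luche reduction (NaBH4, CeCl3·7H2O, MeOH, −78 °C) should give the cis-1,4 allylic alcohol (1R,4S)-4-[(tert-butyldimethylsilyl)oxy]-2-[13-(triisopropylsilyl)tridec-12-yn-1-yl]cyclohex-2-en-1-ol F2. Its now electron-rich alkene would be dihydroxylated (OsO4 cat., NMO) anti to both allylic oxygens to give (1R,2S,3R,4S)-4-[(tert-butyldimethylsilyl)oxy]-2-[13-(triisopropylsilyl)tridec-12-yn-1-yl]cyclohexane-1,2,3-triol F3. The only cis-diol would be closed (2,2-dimethoxypropane, PPTS) to (1R,2S,3R,4S)-4-[(tert-butyldimethylsilyl)oxy]-2,3-(isopropylidenedioxy)-2-[13-(triisopropylsilyl)tridec-12-yn-1-yl]cyclohexan-1-ol F4. Dess–Martin oxidation of the C1 alcohol then comes back to the route at 12.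

Step 9. Fluoride may also cleave the secondary silyl ether, or the desilylation of the hindered silylalkyne may be incomplete. The fallback separates the events. Setting out from 12, TBAF in THF would remove both silyl groups to give (2R,3R,4S)-4-hydroxy-2,3-(isopropylidenedioxy)-2-(tridec-12-yn-1-yl)cyclohexan-1-one F5. Re-silylation of the C4 hydroxyl (TBSCl, imidazole, DMF) would give (2R,3R,4S)-4-[(tert-butyldimethylsilyl)oxy]-2,3-(isopropylidenedioxy)-2-(tridec-12-yn-1-yl)cyclohexan-1-one F6. Catalytic-silver iodination of the free terminal alkyne (NIS, AgNO3 cat., acetone, rt) then comes back to the route at 13.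

Further compounds
F1 | step 12 | 9-octyl-9-borabicyclo[3.3.1]nonane | CCCCCCCCB1C2CCCC1CCC2
F2 | step 7 | (1R,4S)-4-[(tert-butyldimethylsilyl)oxy]-2-[13-(triisopropylsilyl)tridec-12-yn-1-yl]cyclohex-2-en-1-ol | CC(C)(C)[Si](C)(C)O[C@@H]1C=C(CCCCCCCCCCCC#C[Si](C(C)C)(C(C)C)C(C)C)[C@H](O)CC1
F3 | step 7 | (1R,2S,3R,4S)-4-[(tert-butyldimethylsilyl)oxy]-2-[13-(triisopropylsilyl)tridec-12-yn-1-yl]cyclohexane-1,2,3-triol | CC(C)[Si](C(C)C)(C(C)C)C#CCCCCCCCCCCC[C@]1(O)[C@H](O)CC[C@H](O[Si](C)(C)C(C)(C)C)[C@H]1O
F4 | step 7 | (1R,2S,3R,4S)-4-[(tert-butyldimethylsilyl)oxy]-2,3-(isopropylidenedioxy)-2-[13-(triisopropylsilyl)tridec-12-yn-1-yl]cyclohexan-1-ol | CC(C)[Si](C(C)C)(C(C)C)C#CCCCCCCCCCCC[C@]1(OC(C)(C)O2)[C@H](O)CC[C@H](O[Si](C)(C)C(C)(C)C)[C@H]12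
F5 | step 9 | (2R,3R,4S)-4-hydroxy-2,3-(isopropylidenedioxy)-2-(tridec-12-yn-1-yl)cyclohexan-1-one | C#CCCCCCCCCCCC[C@]1(OC(C)(C)O2)C(=O)CC[C@H](O)[C@H]12
F6 | step 9 | (2R,3R,4S)-4-[(tert-butyldimethylsilyl)oxy]-2,3-(isopropylidenedioxy)-2-(tridec-12-yn-1-yl)cyclohexan-1-one | C#CCCCCCCCCCCC[C@]1(OC(C)(C)O2)C(=O)CC[C@H](O[Si](C)(C)C(C)(C)C)[C@H]12
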